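(All runs are calculated with constants of no real substance; noise was put on by code.)

Late in the south-east run, at 90.0 min, I drew up the ledger for substrate, the limiting reagent against the 7 equiv of reagent charged there. Of the charge, 94.5 % stood as product and 4.1 % as substrate. The catalyst, charged at 0.12 mol%, could hold far less substrate than the product entry showed, and the gap of 1.4 percentage points stood beside a scatter of 1 point per reading. So I booked each product entry as one turn of the catalyst. The mean turnover frequency, a reading from that run, came to 8.75 min⁻¹: product made per catalyst per minute.

| flask | substrate | reagent | scavenger | free catalyst | remark | time |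
|---|---|---|---|---|---|---|
| south-east | 0.16 M | 7 equiv | 0.50 equiv | 0.12 mol% | run made earlier |  |
| north | 0.16 M | 11 equiv | 0.50 equiv | 0.12 mol% | run made earlier |  |
| flask | 0.16 M | 5.00 equiv | 0.500 equiv | 0.12 mol% |  | 2.0 h |

| run | time / min | substrate / % | product / % |
|---|---|---|---|
| south-east | 25.0 | 68.4 | 31.4 |
| south-east | 50.0 | 40.2 | 59.8 |
| south-east | 80.0 | 11.2 | 86.9 |
| south-east | 90.0 | 4.1 | 94.5 |
| north | 8.00 | 88.4 | 10.4 |
| north | 20.0 | 74.3 | 25.1 |
| north | 40.0 | 47.0 | 53.3 |
| north | 90.0 | 1.6 | 98.1 |

(standard deviation of a reading: 1 percentage point)

1. part of the substrate that has reacted at 2.0 h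
2. share of the unused reagent that is free and not bound as idle adduct, at 2.0 h

- the analysis behind the earlier runs scatters by 1 percentage point, standard deviation
- the earlier runs do not show how much of reagent is bound; that part of a forecast is a guess

For the asked flask I multiplied that frequency by loading and time, which gave a budget of 126 % of the charge. That budget was larger than the charge, so I expected the flask's substrate, not its catalyst turns, to close the ledger, though at 5.00 equiv of reagent against 7 equiv the frequency might stand lower.

The forecast gave 98 % reacted, between 93 % and 99.8 %, reading “so reagent dependence is weak, roughly saturating”. For the free share it guessed 88 %, between 65 % and 99 %.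

The flask gave 98.6 % reacted and 93.1 % free, so the reacted part fell within the tolerance and the free share stood 5.1 points above the forecast.

    substrate + free catalyst ⇌ catalyst intermediate A (K = 18.0 M⁻¹, k = 2300 M⁻¹ min⁻¹)
    reagent + catalyst intermediate A ⇌ catalyst intermediate B (K = 1.90 M⁻¹, k = 1100 M⁻¹ min⁻¹)
    catalyst intermediate B → catalyst intermediate C (k = 34.0 min⁻¹)
    catalyst intermediate C → released group + catalyst intermediate D (k = 270 min⁻¹)
    catalyst intermediate D → free catalyst + product (k = 26.0 min⁻¹)
    reagent + released group ⇌ idle adduct, settled at all times (K = 2.00 M⁻¹)
    scavenger + released group → scavenged by-product (k = 1.20 M⁻¹ min⁻¹)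

In this flask the budget for 1.00 h was 63.0 % of the charge, and product stood at 64.7 %. The neighbour charged with 0.03 mol% of free catalyst had a quarter of the flask's loading, with all else held. Its budget for 2.0 h was 31.5 %, smaller than its charge, and in that neighbour 65.8 % stayed substrate while 34.2 % had reacted.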